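**Strategy.** The dihydropyran ring (O1, C2 guaiacyl, C3, C4, C5 benzofuranyl, C6) is cut at C3–C4. C3 lies α to the carboxyl-level carbon that becomes CH2OAc, and C4–C5=C6 is an allyl unit whose C6 carries O1. Giving C6 a second, acyl oxygen ties it to that carboxyl carbon as a cis-2-(1-benzofuranylvinyl)-6-aryl-1,3-dioxan-4-one. Ireland–Claisen rearrangement of its silyl ketene acetal forms C3–C4, sets C3 trans to C2, and turns the acetal carbon into the C5=C6 enol ether, contracting the acetal-lactone to the pyran in one operation. The C2 stereocentre comes from asymmetric transfer hydrogenation; both phenols travel as TIPS ethers.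

Key step: step 12

Remark: both phenols are carried as triisopropylsilyl instead of TBS ethers (they must survive ethoxide, hydroxide, coupling base and hydride), and the benzofuran is grown from 2',5'-dimethoxyacetophenone so that the iodination site is unambiguous and no hydroquinone is exposed to the halogenating agent; the key-step skeletons are unchanged.

**Step 1**
Reactants: 1 acetovanillone
Product: 2 1-[3-methoxy-4-(triisopropylsilyloxy)phenyl]ethanone
Conditions: TIPSCl (1.2 equiv), imidazole (2.5 equiv), DMF, rt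
Reagents that add atoms: chlorotriisopropylsilane, CC(C)[Si](Cl)(C(C)C)C(C)C
Why: Imidazole-mediated silyl ether formation masks the acidic phenol before enolate chemistry, and an aryl TIPS ether withstands the alkoxide of step 2 and the hydroxide of step 4.

**Step 2**
Reactants: 2 1-[3-methoxy-4-(triisopropylsilyloxy)phenyl]ethanone; 3 diethyl carbonate
Product: 4 ethyl 3-[3-methoxy-4-(triisopropylsilyloxy)phenyl]-3-oxopropanoate
Conditions: NaH (2.5 equiv), (EtO)2CO (4 equiv), toluene, 80 °C; AcOH quench, 0 °C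
Reagents that add atoms: none
Why: Crossed Claisen condensation of the methyl ketone enolate with a non-enolisable carbonate, driven by formation of the doubly stabilised β-keto ester enolate.

**Step 3**
Reactants: 4 ethyl 3-[3-methoxy-4-(triisopropylsilyloxy)phenyl]-3-oxopropanoate
Product: 5 ethyl (3R)-3-hydroxy-3-[3-methoxy-4-(triisopropylsilyloxy)phenyl]propanoate
Conditions: RuCl[(R,R)-TsDPEN](p-cymene) (1 mol%), HCO2H–Et3N (5:2), EtOAc, 35 °C
Reagents that add atoms: none
Why: Noyori asymmetric transfer hydrogenation of an aryl β-keto ester; the (R,R)-catalyst, which gives (R)-1-arylalkanols through its aryl-oriented six-membered hydride-transfer transition state, should set the (R)-carbinol that becomes pyran C2 (ee to be checked by chiral HPLC).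

**Step 4**
Reactants: 5 ethyl (3R)-3-hydroxy-3-[3-methoxy-4-(triisopropylsilyloxy)phenyl]propanoate
Product: 6 (3R)-3-hydroxy-3-[3-methoxy-4-(triisopropylsilyloxy)phenyl]propanoic acid
Conditions: LiOH·H2O (1.5 equiv), THF–H2O 3:1, 0 °C; 0.5 M HCl to pH 4 at 0 °C; used promptly
Reagents that add atoms: lithium hydroxide, [Li+].[OH-]
Why: Saponification of an unhindered ethyl ester in the cold, which the aryl TIPS ether should tolerate and which does not touch the carbinol centre.

**Step 5**
Reactants: 7 acrolein diethyl acetal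
Product: 9 2-bromo-3,3-diethoxyprop-1-ene, via dibromide 8 (not isolated)
Conditions: Br2 (1.0 equiv), CH2Cl2, −20 °C; evaporate; t-BuOK (1.1 equiv), THF, 0 °C
Reagents that add atoms: bromine, BrBr
Why: Bromine addition to the alkene followed by E2 loss of HBr through the more acidic C2–H (α to bromine and to the acetal) gives the 2-bromoalkene.

**Step 6**
Reactants: 9 2-bromo-3,3-diethoxyprop-1-ene; 10 ethynyltrimethylsilane
Product: 11 [3-(diethoxymethyl)but-3-en-1-yn-1-yl]trimethylsilane
Conditions: PdCl2(PPh3)2 (2 mol%), CuI (4 mol%), Et3N, THF, 40 °C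
Reagents that add atoms: none
Why: Sonogashira coupling of a 1,1-disubstituted vinyl bromide with a terminal alkyne; the acetal is inert to the Pd/Cu/amine medium.

**Step 7**
Reactants: 12 2',5'-dimethoxyacetophenone
Product: 13 1-(4-iodo-2,5-dimethoxyphenyl)ethanone
Conditions: ICl (1.2 equiv), AcOH, 40 °C
Reagents that add atoms: iodine monochloride, ClI
Why: Electrophilic aromatic iodination goes to C4 (ortho to the 5-methoxy group, para to the acetyl group), the position taken in other 1-substituted 2,5-dimethoxybenzenes, and the diether cannot be oxidised to a quinone.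

**Step 8**
Reactants: 13 1-(4-iodo-2,5-dimethoxyphenyl)ethanone
Product: 14 1-(2,5-dihydroxy-4-iodophenyl)ethanone
Conditions: BBr3 (3 equiv), CH2Cl2, −78 → 0 °C; H2O
Reagents that add atoms: none
Why: Lewis-acid cleavage of both aryl methyl ethers with BBr3, to which the ketone and the aryl iodide are inert.

**Step 9**
Reactants: 14 1-(2,5-dihydroxy-4-iodophenyl)ethanone; 11 [3-(diethoxymethyl)but-3-en-1-yn-1-yl]trimethylsilane
Product: 17 1-[2-(3,3-diethoxyprop-1-en-2-yl)-5-hydroxy-1-benzofuran-6-yl]ethanone, via terminal enyne 15 (not isolated), via alkynylphenol 16 (not isolated)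
Conditions: PdCl2(PPh3)2 (3 mol%), CuI (6 mol%), CsF (2 equiv), Et3N (3 equiv), wet DMF, 60 °C, Ar
Reagents that add atoms: none
Why: Fluoride-triggered in situ desilylation feeds the volatile enyne slowly into a Sonogashira coupling, and the o-alkynylphenol, whose alkyne is para to the acetyl group, closes by Cu/base-mediated 5-endo-dig heteroannulation; the chelated hydroxyl ortho to the acetyl group cannot reach the alkyne, so only one benzofuran can form.

**Step 10**
Reactants: 17 1-[2-(3,3-diethoxyprop-1-en-2-yl)-5-hydroxy-1-benzofuran-6-yl]ethanone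
Product: 18 1-[2-(3,3-diethoxyprop-1-en-2-yl)-5-(triisopropylsilyloxy)-1-benzofuran-6-yl]ethanone
Conditions: TIPSCl (1.3 equiv), imidazole (2.5 equiv), DMAP (cat.), DMF, 40 °C
Reagents that add atoms: chlorotriisopropylsilane, CC(C)[Si](Cl)(C(C)C)C(C)C
Why: Silyl ether formation at the only remaining hydroxyl under non-Lewis-acidic conditions that leave the unsaturated acetal intact.

**Step 11**
Reactants: 6 (3R)-3-hydroxy-3-[3-methoxy-4-(triisopropylsilyloxy)phenyl]propanoic acid; 18 1-[2-(3,3-diethoxyprop-1-en-2-yl)-5-(triisopropylsilyloxy)-1-benzofuran-6-yl]ethanone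
Product: 20 (2S,6R)-2-{1-[6-acetyl-5-(triisopropylsilyloxy)-1-benzofuran-2-yl]ethenyl}-6-[3-methoxy-4-(triisopropylsilyloxy)phenyl]-1,3-dioxan-4-one (2,6-cis), via bis-TMS hydroxy acid 19 (not isolated)
Conditions: HMDS (1.2 equiv), TMSCl (cat.), CH2Cl2, 40 °C, evaporate; 18 (1.0 equiv), TMSOTf (10 mol%), CH2Cl2, −78 → −30 °C; pyridine quench; Et3N-deactivated silica
Reagents that add atoms: none
Why: Noyori-type TMSOTf-catalysed acetal exchange between a bis-silylated β-hydroxy acid and a dialkyl acetal, the low-temperature route to 2,6-disubstituted 1,3-dioxan-4-ones; the new acetal centre should form cis to the aryl group because both substituents are then equatorial on the dioxanone half-chair.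

**Step 12**
Reactants: 20 (2S,6R)-2-{1-[6-acetyl-5-(triisopropylsilyloxy)-1-benzofuran-2-yl]ethenyl}-6-[3-methoxy-4-(triisopropylsilyloxy)phenyl]-1,3-dioxan-4-one
Product: 23 (2R,3R)-5-[6-acetyl-5-(triisopropylsilyloxy)-1-benzofuran-2-yl]-2-[3-methoxy-4-(triisopropylsilyloxy)phenyl]-3,4-dihydro-2H-pyran-3-carboxylic acid (2,3-trans), via silyl ketene acetal 21 (not isolated), via rearranged silyl ester 22 (not isolated)
Conditions: TMSCl–Et3N (6 equiv each), THF, −95 °C; LDA (3.0 equiv); −95 → 23 °C (40 °C if needed); aq. citric acid–THF, pH 4, 0 °C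
Reagents that add atoms: none
Why: Proposed new method: in situ LDA/TMSCl silylation converts the lactone into its endocyclic silyl ketene acetal 21 (the methyl ketone becomes an enol silane and returns on work-up), in which C5=C4(OTMS)–O3–C2–C(benzofuranyl)=CH2 of the dioxanone is an allyl vinyl ether whose allylic carbon is the acetal carbon; a [3,3]-shift joins C5 to the vinyl CH2 and breaks O3–C2, as in the closest known reaction type, the Ireland–Claisen ring contraction of alkenyl-substituted lactones (6-alkenyl-1,4-dioxan-2-ones to dihydropyrans), extended here to a lactone acetal. The dihydropyran (O1, the aryl-bearing carbon, old C5, the two vinyl carbons and the former acetal carbon) closes by this sigmatropic reorganisation through a boat-like, bicyclo[2.2.2]-type transition state, not by a polar cyclisation. The new stereocentre, pyran C3, is controlled by the acetal centre of 20: in the cis isomer the vinyl group sits on the aryl face of the dioxanone, the tether allows C–C bonding only on that face, and once the old ring has opened the carboxyl group lies trans to the aryl group. The step needs silylation to outrun E1cB expulsion of O1 from the lactone enolate (internal TMSCl quench at −95 °C) and a diastereomerically pure cis acetal, because the trans acetal would lead to the cis acid; the ring-bound ketene acetal has only one geometry. The breaking bond is an acetal C–O bond and the enol ether formed is conjugated with the benzofuran, which should make the shift easier than in the known ether cases.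

**Step 13**
Reactants: 23 (2R,3R)-5-[6-acetyl-5-(triisopropylsilyloxy)-1-benzofuran-2-yl]-2-[3-methoxy-4-(triisopropylsilyloxy)phenyl]-3,4-dihydro-2H-pyran-3-carboxylic acid
Product: 24 {(2R,3S)-5-[6-(1-hydroxyethyl)-5-(triisopropylsilyloxy)-1-benzofuran-2-yl]-2-[3-methoxy-4-(triisopropylsilyloxy)phenyl]-3,4-dihydro-2H-pyran-3-yl}methanol (both carbinol epimers)
Conditions: LiAlH4 (3 equiv), THF, 0 °C → rt; Rochelle salt work-up
Reagents that add atoms: none
Why: LiAlH4 reduction of the carboxylic acid to the primary alcohol; the ketone is reduced too (corrected in step 14), while the enol ether, the aryl TIPS ethers and both ring stereocentres are not affected.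

**Step 14**
Reactants: 24 {(2R,3S)-5-[6-(1-hydroxyethyl)-5-(triisopropylsilyloxy)-1-benzofuran-2-yl]-2-[3-methoxy-4-(triisopropylsilyloxy)phenyl]-3,4-dihydro-2H-pyran-3-yl}methanol
Product: 25 1-{2-[(2R,3S)-3-(hydroxymethyl)-2-[3-methoxy-4-(triisopropylsilyloxy)phenyl]-3,4-dihydro-2H-pyran-5-yl]-5-(triisopropylsilyloxy)-1-benzofuran-6-yl}ethanone
Conditions: activated MnO2 (20 equiv), CH2Cl2, rt
Reagents that add atoms: none
Why: MnO2 oxidation is selective for the benzylic secondary alcohol over the saturated primary alcohol and is neutral, so the enol ether is safe.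

**Step 15**
Reactants: 25 1-{2-[(2R,3S)-3-(hydroxymethyl)-2-[3-methoxy-4-(triisopropylsilyloxy)phenyl]-3,4-dihydro-2H-pyran-5-yl]-5-(triisopropylsilyloxy)-1-benzofuran-6-yl}ethanone
Product: 26 {(2R,3S)-5-[6-acetyl-5-(triisopropylsilyloxy)-1-benzofuran-2-yl]-2-[3-methoxy-4-(triisopropylsilyloxy)phenyl]-3,4-dihydro-2H-pyran-3-yl}methyl acetate
Conditions: Ac2O (1.5 equiv), pyridine, DMAP (5 mol%), CH2Cl2, 0 °C
Reagents that add atoms: acetic anhydride, CC(=O)OC(C)=O
Why: DMAP-catalysed acylation of the primary alcohol, the only free hydroxyl group.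

**Step 16**
Reactants: 26 {(2R,3S)-5-[6-acetyl-5-(triisopropylsilyloxy)-1-benzofuran-2-yl]-2-[3-methoxy-4-(triisopropylsilyloxy)phenyl]-3,4-dihydro-2H-pyran-3-yl}methyl acetate
Product: 27 propolis-benzofuran A, [(2R,3S)-5-(6-acetyl-5-hydroxy-1-benzofuran-2-yl)-2-(4-hydroxy-3-methoxyphenyl)-3,4-dihydro-2H-pyran-3-yl]methyl acetate
Conditions: TBAF (2.4 equiv), AcOH (3 equiv), THF, 0 °C
Reagents that add atoms: none
Why: Fluoride cleavage of both aryl silyl ethers, buffered with acetic acid so that the phenoxides are protonated at once and neither the acetate nor the enol ether is attacked.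

**Compound list**

1 | acetovanillone | CC(=O)c1ccc(O)c(OC)c1 | starting material
2 | 1-[3-methoxy-4-(triisopropylsilyloxy)phenyl]ethanone | CC(=O)c1ccc(O[Si](C(C)C)(C(C)C)C(C)C)c(OC)c1 | intermediate
3 | diethyl carbonate | CCOC(=O)OCC | starting material
4 | ethyl 3-[3-methoxy-4-(triisopropylsilyloxy)phenyl]-3-oxopropanoate | CCOC(=O)CC(=O)c1ccc(O[Si](C(C)C)(C(C)C)C(C)C)c(OC)c1 | intermediate
5 | ethyl (3R)-3-hydroxy-3-[3-methoxy-4-(triisopropylsilyloxy)phenyl]propanoate | CCOC(=O)C[C@@H](O)c1ccc(O[Si](C(C)C)(C(C)C)C(C)C)c(OC)c1 | intermediate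
6 | (3R)-3-hydroxy-3-[3-methoxy-4-(triisopropylsilyloxy)phenyl]propanoic acid | OC(=O)C[C@@H](O)c1ccc(O[Si](C(C)C)(C(C)C)C(C)C)c(OC)c1 | intermediate
7 | acrolein diethyl acetal | C=CC(OCC)OCC | starting material
8 | 2,3-dibromo-1,1-diethoxypropane | CCOC(OCC)C(Br)CBr | intermediate (not isolated)
9 | 2-bromo-3,3-diethoxyprop-1-ene | CCOC(OCC)C(Br)=C | intermediate
10 | ethynyltrimethylsilane | C#C[Si](C)(C)C | starting material
11 | [3-(diethoxymethyl)but-3-en-1-yn-1-yl]trimethylsilane | CCOC(OCC)C(=C)C#C[Si](C)(C)C | intermediate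
12 | 2',5'-dimethoxyacetophenone | CC(=O)c1cc(OC)ccc1OC | starting material
13 | 1-(4-iodo-2,5-dimethoxyphenyl)ethanone | CC(=O)c1cc(OC)c(I)cc1OC | intermediate
14 | 1-(2,5-dihydroxy-4-iodophenyl)ethanone | CC(=O)c1cc(O)c(I)cc1O | intermediate
15 | 2-(diethoxymethyl)but-1-en-3-yne | CCOC(OCC)C(=C)C#C | intermediate (not isolated)
16 | 1-{4-[3-(diethoxymethyl)but-3-en-1-yn-1-yl]-2,5-dihydroxyphenyl}ethanone | CCOC(OCC)C(=C)C#Cc1cc(O)c(C(C)=O)cc1O | intermediate (not isolated)
17 | 1-[2-(3,3-diethoxyprop-1-en-2-yl)-5-hydroxy-1-benzofuran-6-yl]ethanone | CCOC(OCC)C(=C)c1cc2cc(O)c(C(C)=O)cc2o1 | intermediate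
18 | 1-[2-(3,3-diethoxyprop-1-en-2-yl)-5-(triisopropylsilyloxy)-1-benzofuran-6-yl]ethanone | CCOC(OCC)C(=C)c1cc2cc(O[Si](C(C)C)(C(C)C)C(C)C)c(C(C)=O)cc2o1 | intermediate
19 | trimethylsilyl (3R)-3-[3-methoxy-4-(triisopropylsilyloxy)phenyl]-3-(trimethylsilyloxy)propanoate | C[Si](C)(C)OC(=O)C[C@@H](O[Si](C)(C)C)c1ccc(O[Si](C(C)C)(C(C)C)C(C)C)c(OC)c1 | intermediate (not isolated)
20 | (2S,6R)-2-{1-[6-acetyl-5-(triisopropylsilyloxy)-1-benzofuran-2-yl]ethenyl}-6-[3-methoxy-4-(triisopropylsilyloxy)phenyl]-1,3-dioxan-4-one (cis) | COc1cc([C@@H]2O[C@H](C(=C)c3cc4cc(O[Si](C(C)C)(C(C)C)C(C)C)c(C(C)=O)cc4o3)OC(=O)C2)ccc1O[Si](C(C)C)(C(C)C)C(C)C | intermediate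
21 | silyl ketene acetal of 20 (ring C=C(OSiMe3), ketone as trimethylsilyl enol ether, configuration as in 20) | COc1cc([C@@H]2O[C@H](C(=C)c3cc4cc(O[Si](C(C)C)(C(C)C)C(C)C)c(C(=C)O[Si](C)(C)C)cc4o3)OC(O[Si](C)(C)C)=C2)ccc1O[Si](C(C)C)(C(C)C)C(C)C | intermediate (not isolated)
22 | trimethylsilyl ester of 23 with the ketone as trimethylsilyl enol ether | COc1cc([C@@H]2OC=C(c3cc4cc(O[Si](C(C)C)(C(C)C)C(C)C)c(C(=C)O[Si](C)(C)C)cc4o3)C[C@H]2C(=O)O[Si](C)(C)C)ccc1O[Si](C(C)C)(C(C)C)C(C)C | intermediate (not isolated)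
23 | (2R,3R)-5-[6-acetyl-5-(triisopropylsilyloxy)-1-benzofuran-2-yl]-2-[3-methoxy-4-(triisopropylsilyloxy)phenyl]-3,4-dihydro-2H-pyran-3-carboxylic acid (trans) | COc1cc([C@@H]2OC=C(c3cc4cc(O[Si](C(C)C)(C(C)C)C(C)C)c(C(C)=O)cc4o3)C[C@H]2C(=O)O)ccc1O[Si](C(C)C)(C(C)C)C(C)C | intermediate
24 | {(2R,3S)-5-[6-(1-hydroxyethyl)-5-(triisopropylsilyloxy)-1-benzofuran-2-yl]-2-[3-methoxy-4-(triisopropylsilyloxy)phenyl]-3,4-dihydro-2H-pyran-3-yl}methanol (carbinol epimers) | COc1cc([C@@H]2OC=C(c3cc4cc(O[Si](C(C)C)(C(C)C)C(C)C)c(C(C)O)cc4o3)C[C@H]2CO)ccc1O[Si](C(C)C)(C(C)C)C(C)C | intermediate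
25 | 1-{2-[(2R,3S)-3-(hydroxymethyl)-2-[3-methoxy-4-(triisopropylsilyloxy)phenyl]-3,4-dihydro-2H-pyran-5-yl]-5-(triisopropylsilyloxy)-1-benzofuran-6-yl}ethanone | COc1cc([C@@H]2OC=C(c3cc4cc(O[Si](C(C)C)(C(C)C)C(C)C)c(C(C)=O)cc4o3)C[C@H]2CO)ccc1O[Si](C(C)C)(C(C)C)C(C)C | intermediate
26 | {(2R,3S)-5-[6-acetyl-5-(triisopropylsilyloxy)-1-benzofuran-2-yl]-2-[3-methoxy-4-(triisopropylsilyloxy)phenyl]-3,4-dihydro-2H-pyran-3-yl}methyl acetate | COc1cc([C@@H]2OC=C(c3cc4cc(O[Si](C(C)C)(C(C)C)C(C)C)c(C(C)=O)cc4o3)C[C@H]2COC(C)=O)ccc1O[Si](C(C)C)(C(C)C)C(C)C | intermediate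
27 | propolis-benzofuran A, [(2R,3S)-5-(6-acetyl-5-hydroxy-1-benzofuran-2-yl)-2-(4-hydroxy-3-methoxyphenyl)-3,4-dihydro-2H-pyran-3-yl]methyl acetate | COc1cc([C@@H]2OC=C(c3cc4cc(O)c(C(C)=O)cc4o3)C[C@H]2COC(C)=O)ccc1O | target

**Totals.** 16 steps in all; longest linear sequence 10 steps (for example 12 → 13 → 14 → 17 → 18 → 20 → 23 → 24 → 25 → 26 → 27; the arms from 1 and from 7 are equally long).

**Steps most likely to fail**

1. Step 12 (Proposed new method). What may go wrong:
   - β-elimination of the ring oxygen from the lactone enolate before it is silylated;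
   - ionisation of the allylic acetal instead of a concerted shift, which would erase the facial relay from the acetal centre;
   - loss of the labile ketene acetal before the boat transition state is reached.

   Fallback with known chemistry, a hetero-Diels–Alder bypass that sets out from 17 and comes back at 27. Mild acetal hydrolysis of 17 (acetone–H2O, PPTS, rt) should give 2-(6-acetyl-5-hydroxy-1-benzofuran-2-yl)prop-2-enal F1, whose chelated phenol needs no protection in a base-free sequence. Commercial (E)-coniferyl alcohol is silylated through its phenoxide (NaH 1.0 equiv, TIPSCl, THF, 0 °C) to (E)-3-[3-methoxy-4-(triisopropylsilyloxy)phenyl]prop-2-en-1-ol F2 and acetylated (Ac2O, pyridine) to its acetate F3. Thermal inverse-electron-demand oxa-Diels–Alder reaction of the 1-oxadiene F1 with excess F3 (toluene, 90 °C, BHT) forms O1–C2 and C3–C4; the nucleophilic alkene carbon bonds to the enal CH2 terminus, and the E-alkene fixes aryl and CH2OAc trans. It should give the racemic trans cycloadduct mono-TIPS ether F4. TBAF/AcOH then gives racemic propolis-benzofuran A F5, and preparative chromatography on a chiral stationary phase delivers 27. This route gives up the asymmetric relay and relies on resolution.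

2. Step 11. What may go wrong:
   - stalling of the acetal exchange for want of a driving force;
   - conjugate capture or oligomerisation of the ethoxy-allyl cation;
   - ionisation at the electron-rich benzylic C–O bond with loss of configuration or elimination to the cinnamate.

   Fallback, the carbonyl route, from 18 (and 19) back to 20. Hydrolysis of 18 (wet acetone, PPTS, rt) should give 2-[6-acetyl-5-(triisopropylsilyloxy)-1-benzofuran-2-yl]prop-2-enal F6. This is condensed at once with 19 (TMSOTf 5 mol%, CH2Cl2, −78 °C), the classical aldehyde version of the dioxanone synthesis. The Lewis acid then activates a carbonyl group and not an acetal, hexamethyldisiloxane is the thermodynamic sink, and the cis isomer 20 is the expected product.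

3. Step 9. What may go wrong:
   - oligomerisation or oxidative dimerisation of the liberated enyne;
   - incomplete heteroannulation of the alkynylphenol.

   Fallback, making the benzofuran first and forming the C2–vinyl bond by cross-coupling, from 14 back to 18. Sonogashira coupling of 14 with 10 (PdCl2(PPh3)2, CuI, Et3N, THF) should give 1-{2,5-dihydroxy-4-[(trimethylsilyl)ethynyl]phenyl}ethanone F7. TBAF in THF at 60 °C should desilylate and cyclise it to 1-(5-hydroxy-1-benzofuran-6-yl)ethanone F8. TIPSCl/imidazole gives its silyl ether F9. Iridium-catalysed C–H borylation ([Ir(OMe)(cod)]2, dtbpy, B2pin2, THF, rt), selective for the unhindered benzofuran C2–H, gives the 2-pinacolboronate F10. Suzuki–Miyaura coupling with 9 (Pd(dppf)Cl2, K3PO4, THF–H2O, 50 °C) then leads to 18.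

**Further compounds**

F1 | step 12 | 2-(6-acetyl-5-hydroxy-1-benzofuran-2-yl)prop-2-enal | O=CC(=C)c1cc2cc(O)c(C(C)=O)cc2o1
F2 | step 12 | (E)-3-[3-methoxy-4-(triisopropylsilyloxy)phenyl]prop-2-en-1-ol | OC/C=C/c1ccc(O[Si](C(C)C)(C(C)C)C(C)C)c(OC)c1
F3 | step 12 | (E)-3-[3-methoxy-4-(triisopropylsilyloxy)phenyl]prop-2-en-1-yl acetate | CC(=O)OC/C=C/c1ccc(O[Si](C(C)C)(C(C)C)C(C)C)c(OC)c1
F4 | step 12 | racemic trans-[5-(6-acetyl-5-hydroxy-1-benzofuran-2-yl)-2-[3-methoxy-4-(triisopropylsilyloxy)phenyl]-3,4-dihydro-2H-pyran-3-yl]methyl acetate (one enantiomer drawn) | COc1cc([C@@H]2OC=C(c3cc4cc(O)c(C(C)=O)cc4o3)C[C@H]2COC(C)=O)ccc1O[Si](C(C)C)(C(C)C)C(C)C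
F5 | step 12 | racemic propolis-benzofuran A, trans racemate (one enantiomer drawn) | COc1cc([C@@H]2OC=C(c3cc4cc(O)c(C(C)=O)cc4o3)C[C@H]2COC(C)=O)ccc1O
F6 | step 11 | 2-[6-acetyl-5-(triisopropylsilyloxy)-1-benzofuran-2-yl]prop-2-enal | O=CC(=C)c1cc2cc(O[Si](C(C)C)(C(C)C)C(C)C)c(C(C)=O)cc2o1
F7 | step 9 | 1-{2,5-dihydroxy-4-[(trimethylsilyl)ethynyl]phenyl}ethanone | CC(=O)c1cc(O)c(C#C[Si](C)(C)C)cc1O
F8 | step 9 | 1-(5-hydroxy-1-benzofuran-6-yl)ethanone | CC(=O)c1cc2occc2cc1O
F9 | step 9 | 1-[5-(triisopropylsilyloxy)-1-benzofuran-6-yl]ethanone | CC(=O)c1cc2occc2cc1O[Si](C(C)C)(C(C)C)C(C)C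
F10 | step 9 | 1-[2-(4,4,5,5-tetramethyl-1,3,2-dioxaborolan-2-yl)-5-(triisopropylsilyloxy)-1-benzofuran-6-yl]ethanone | CC(=O)c1cc2oc(B3OC(C)(C)C(C)(C)O3)cc2cc1O[Si](C(C)C)(C(C)C)C(C)C
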